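Assumption: the target has no stereocentre and no configurationally stable axis, so it is achiral and there is no enantiomer to select; compounds 1, 2 and 3 are taken as catalogue materials.

**Retrosynthetic overview**
1. No ring is built. The three benzene rings are bought as 4,5-dibromocatechol (1, ring B), 3,5-dibromo-2-fluorobenzaldehyde (2, ring A) and 5-bromo-2-fluoroaniline (3, ring C); only two C–O bonds, one C–Br bond and one C–I bond are made.
2. Last disconnection: the ring A phenol comes from an aryl aldehyde (Baeyer–Villiger/Dakin). The CHO first activates the SNAr and keeps ring A inert to bromine and to diazonium ions.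
3. Key disconnection: the ring B–O–ring C ether comes from the hindered ring B phenol and a 2-fluoroarenediazonium salt. The diazonio group activates fluoride displacement and is then exchanged for the iodine.
4. The third ring B bromine comes from bromination of the free ring B phenol at its only open ortho/para position.
5. Joining order: ring A to ring B by SNAr mono-arylation of 1 with 2, then ring C onto ring B.

**Route**

Step 1
Reactants: 3 5-bromo-2-fluoroaniline
Product: 4 5-bromo-2-fluorobenzenediazonium tetrafluoroborate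
Conditions: t-BuONO (1.2 equiv), 48% aq HBF4 (2 equiv), EtOH, 0 °C; precipitate with Et2O, dry, store cold and dark
Reagents that add atoms: tert-butyl nitrite CC(C)(C)ON=O; tetrafluoroboric acid [H+].F[B-](F)(F)F
Why: Standard diazotisation of an aniline with an alkyl nitrite in HBF4 gives the isolable, non-nucleophilic tetrafluoroborate salt.

Step 2
Reactants: 1 4,5-dibromocatechol (2 equiv); 2 3,5-dibromo-2-fluorobenzaldehyde
Product: 5 3,5-dibromo-2-(4,5-dibromo-2-hydroxyphenoxy)benzaldehyde
Conditions: K2CO3 (1.1 equiv), degassed DMF, 60 °C, Ar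
Reagents that add atoms: none
Why: SNAr of a phenoxide on a 2-fluorobenzaldehyde (F activated by ortho-CHO and ortho/para-Br); the catechol is symmetric, so either OH gives the same mono-ether, and excess 1 suppresses double arylation.

Step 3
Reactants: 5 3,5-dibromo-2-(4,5-dibromo-2-hydroxyphenoxy)benzaldehyde
Product: 6 3,5-dibromo-2-(3,4,5-tribromo-2-hydroxyphenoxy)benzaldehyde
Conditions: Br2 (1.05 equiv), NaOAc (1.2 equiv), AcOH, 20 °C
Reagents that add atoms: bromine BrBr
Why: Electrophilic aromatic bromination goes to the only free ortho/para position of the ring B phenol (ortho to OH), while ring A is deactivated by its CHO.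

Step 4
Reactants: 6 3,5-dibromo-2-(3,4,5-tribromo-2-hydroxyphenoxy)benzaldehyde; 4 5-bromo-2-fluorobenzenediazonium tetrafluoroborate (1.3 equiv)
Product: 9 3,5-dibromo-2-[3,4,5-tribromo-2-(4-bromo-2-iodophenoxy)phenoxy]benzaldehyde, via sodium phenolate 7 (not isolated), via aryloxydiazonium tetrafluoroborate 8 (not isolated)
Conditions: NaH (1.0 equiv), THF, 0 °C; solvent swap to MeCN; add dropwise to 4 in MeCN, −30 → 0 °C, dark; then KI (3 equiv), H2O, 0 → 20 °C; Na2S2O3 work-up
Reagents that add atoms: potassium iodide [K+].[I-]; sodium hydride [Na+].[H-] (its sodium stays only in intermediate 7)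
Why: Proposed new method: diazonio-activated SNAr etherification followed by iododediazoniation in one flask. The diazonio group is the strongest SNAr activator available, so the phenoxide 7 should displace the ortho fluoride irreversibly (NaF precipitates); 7 has every ortho/para carbon substituted, so C-azo coupling is blocked, O–N diazo-ether formation is reversible, and this electron-poor phenoxide is a poor one-electron reductant; iodide then converts the surviving N2+ of 8 into the ring C iodine. The closest known reactions are displacement of ortho/para halide in arenediazonium ions by hydroxide or halide, fluoride-displacing diaryl ether SNAr on 2-fluoronitroarenes, and Sandmeyer-type iodination.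

Step 5
Reactants: 9 3,5-dibromo-2-[3,4,5-tribromo-2-(4-bromo-2-iodophenoxy)phenoxy]benzaldehyde
Product: 11 Bromoiesol B (3,5-dibromo-2-[3,4,5-tribromo-2-(4-bromo-2-iodophenoxy)phenoxy]phenol), via aryl formate 10 (not isolated)
Conditions: mCPBA (2 equiv), CH2Cl2, 40 °C; aq Na2S2O3 wash (returns any aryl-λ3-iodane to ArI); then MeOH, Et3N (0.2 equiv), 20 °C
Reagents that add atoms: 3-chloroperoxybenzoic acid OOC(=O)c1cccc(Cl)c1
Why: Baeyer–Villiger (Dakin-type) oxidation in which the ortho-aryloxy-substituted aryl group migrates in the Criegee intermediate to give the aryl formate, which is methanolysed to the phenol.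

**Compound list**
1 | 4,5-dibromobenzene-1,2-diol (4,5-dibromocatechol) | Oc1cc(Br)c(Br)cc1O | starting material
2 | 3,5-dibromo-2-fluorobenzaldehyde | O=Cc1cc(Br)cc(Br)c1F | starting material
3 | 5-bromo-2-fluoroaniline | Nc1cc(Br)ccc1F | starting material
4 | 5-bromo-2-fluorobenzenediazonium tetrafluoroborate | N#[N+]c1cc(Br)ccc1F.F[B-](F)(F)F | intermediate
5 | 3,5-dibromo-2-(4,5-dibromo-2-hydroxyphenoxy)benzaldehyde | O=Cc1cc(Br)cc(Br)c1Oc1cc(Br)c(Br)cc1O | intermediate
6 | 3,5-dibromo-2-(3,4,5-tribromo-2-hydroxyphenoxy)benzaldehyde | O=Cc1cc(Br)cc(Br)c1Oc1cc(Br)c(Br)c(Br)c1O | intermediate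
7 | sodium 2,3,4-tribromo-6-(2,4-dibromo-6-formylphenoxy)phenolate | O=Cc1cc(Br)cc(Br)c1Oc1cc(Br)c(Br)c(Br)c1[O-].[Na+] | intermediate (not isolated)
8 | 5-bromo-2-[2,3,4-tribromo-6-(2,4-dibromo-6-formylphenoxy)phenoxy]benzenediazonium tetrafluoroborate | O=Cc1cc(Br)cc(Br)c1Oc1cc(Br)c(Br)c(Br)c1Oc1ccc(Br)cc1[N+]#N.F[B-](F)(F)F | intermediate (not isolated)
9 | 3,5-dibromo-2-[3,4,5-tribromo-2-(4-bromo-2-iodophenoxy)phenoxy]benzaldehyde | O=Cc1cc(Br)cc(Br)c1Oc1cc(Br)c(Br)c(Br)c1Oc1ccc(Br)cc1I | intermediate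
10 | 3,5-dibromo-2-[3,4,5-tribromo-2-(4-bromo-2-iodophenoxy)phenoxy]phenyl formate | O=COc1cc(Br)cc(Br)c1Oc1cc(Br)c(Br)c(Br)c1Oc1ccc(Br)cc1I | intermediate (not isolated)
11 | Bromoiesol B, 3,5-dibromo-2-[3,4,5-tribromo-2-(4-bromo-2-iodophenoxy)phenoxy]phenol | Oc1cc(Br)cc(Br)c1Oc1cc(Br)c(Br)c(Br)c1Oc1ccc(Br)cc1I | target

**Step count**
Total steps: 5. Longest linear sequence: 4 (steps 2, 3, 4, 5); step 1 is a one-step side branch.

**Three steps most likely to fail**

Step 4 (the proposed new step). The risks are homolysis of the reversibly formed diazo ether or electron transfer from the phenoxide, which would give reduced or scrambled arenes, and slow attack by the hindered phenoxide. The fallback uses known chemistry only, sets out from 6 and comes back at 8. Phenol 6 is arylated with commercial 4-bromo-1-fluoro-2-nitrobenzene (K2CO3, DMF, 60 °C) to give 3,5-dibromo-2-[3,4,5-tribromo-2-(4-bromo-2-nitrophenoxy)phenoxy]benzaldehyde F1. The nitro group is reduced (Fe, NH4Cl, EtOH/H2O, 70 °C) to 2-[2-(2-amino-4-bromophenoxy)-3,4,5-tribromophenoxy]-3,5-dibromobenzaldehyde F2. F2 is used crude because it carries both an amine and an aldehyde; it is diazotised at once in aqueous acid (NaNO2, 48% HBF4, AcOH, 0 °C), where any imine is hydrolysed. This gives the tetrafluoroborate 8, which is treated with KI as in step 4 to reach 9.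

Step 2. The risks are double arylation of the catechol and air oxidation of the catechol under base. The fallback sets out from 2 and comes back at 6, bypassing 5. Aldehyde 2 is coupled with commercial 4-bromo-2-methoxyphenol (K2CO3, DMF, 70 °C), which has only one OH, to give 3,5-dibromo-2-(4-bromo-2-methoxyphenoxy)benzaldehyde F3. The methyl ether is cleaved with BBr3 (CH2Cl2, −78 → 0 °C, aqueous work-up) to give 3,5-dibromo-2-(4-bromo-2-hydroxyphenoxy)benzaldehyde F4. Dibromination of F4 (Br2, 2.1 equiv, NaOAc, AcOH) at the free ortho and para positions of the ring B phenol then gives 6 directly.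

Step 5. The risks are that the doubly brominated aryl group migrates too slowly, so that hydride migration gives the benzoic acid, and that the peracid partly oxidises the aryl iodide. The fallback avoids peracid and aryl migration, sets out from 9 and comes back at 11. Pinnick oxidation (NaClO2, NaH2PO4, 2-methyl-2-butene, t-BuOH/THF/H2O) gives 3,5-dibromo-2-[3,4,5-tribromo-2-(4-bromo-2-iodophenoxy)phenoxy]benzoic acid F5. Curtius rearrangement (DPPA, Et3N, toluene/t-BuOH, 85 °C) passes through the corresponding benzoyl azide F6 and the aryl isocyanate F7 to tert-butyl N-{3,5-dibromo-2-[3,4,5-tribromo-2-(4-bromo-2-iodophenoxy)phenoxy]phenyl}carbamate F8. TFA in CH2Cl2 liberates 3,5-dibromo-2-[3,4,5-tribromo-2-(4-bromo-2-iodophenoxy)phenoxy]aniline F9. Diazotisation (NaNO2, H2SO4/AcOH, 0 °C) gives the corresponding benzenediazonium hydrogensulfate F10, which is hydroxylated by the Cu2O/excess aqueous Cu(NO3)2 hydroxydediazoniation to give 11.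

**Further compounds**
F1 | step 4 | 3,5-dibromo-2-[3,4,5-tribromo-2-(4-bromo-2-nitrophenoxy)phenoxy]benzaldehyde | O=Cc1cc(Br)cc(Br)c1Oc1cc(Br)c(Br)c(Br)c1Oc1ccc(Br)cc1[N+](=O)[O-]
F2 | step 4 | 2-[2-(2-amino-4-bromophenoxy)-3,4,5-tribromophenoxy]-3,5-dibromobenzaldehyde | O=Cc1cc(Br)cc(Br)c1Oc1cc(Br)c(Br)c(Br)c1Oc1ccc(Br)cc1N
F3 | step 2 | 3,5-dibromo-2-(4-bromo-2-methoxyphenoxy)benzaldehyde | O=Cc1cc(Br)cc(Br)c1Oc1ccc(Br)cc1OC
F4 | step 2 | 3,5-dibromo-2-(4-bromo-2-hydroxyphenoxy)benzaldehyde | O=Cc1cc(Br)cc(Br)c1Oc1ccc(Br)cc1O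
F5 | step 5 | 3,5-dibromo-2-[3,4,5-tribromo-2-(4-bromo-2-iodophenoxy)phenoxy]benzoic acid | OC(=O)c1cc(Br)cc(Br)c1Oc1cc(Br)c(Br)c(Br)c1Oc1ccc(Br)cc1I
F6 | step 5 | 3,5-dibromo-2-[3,4,5-tribromo-2-(4-bromo-2-iodophenoxy)phenoxy]benzoyl azide | [N-]=[N+]=NC(=O)c1cc(Br)cc(Br)c1Oc1cc(Br)c(Br)c(Br)c1Oc1ccc(Br)cc1I
F7 | step 5 | 3,5-dibromo-2-[3,4,5-tribromo-2-(4-bromo-2-iodophenoxy)phenoxy]phenyl isocyanate | O=C=Nc1cc(Br)cc(Br)c1Oc1cc(Br)c(Br)c(Br)c1Oc1ccc(Br)cc1I
F8 | step 5 | tert-butyl N-{3,5-dibromo-2-[3,4,5-tribromo-2-(4-bromo-2-iodophenoxy)phenoxy]phenyl}carbamate | CC(C)(C)OC(=O)Nc1cc(Br)cc(Br)c1Oc1cc(Br)c(Br)c(Br)c1Oc1ccc(Br)cc1I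
F9 | step 5 | 3,5-dibromo-2-[3,4,5-tribromo-2-(4-bromo-2-iodophenoxy)phenoxy]aniline | Nc1cc(Br)cc(Br)c1Oc1cc(Br)c(Br)c(Br)c1Oc1ccc(Br)cc1I
F10 | step 5 | 3,5-dibromo-2-[3,4,5-tribromo-2-(4-bromo-2-iodophenoxy)phenoxy]benzenediazonium hydrogensulfate | N#[N+]c1cc(Br)cc(Br)c1Oc1cc(Br)c(Br)c(Br)c1Oc1ccc(Br)cc1I.OS(=O)(=O)[O-]
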